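(The data stem from a simulated flask with made-up constants, noise included.)

common to all: left-handed substrate 20 mM; right-handed substrate 20 mM; gas 7.8 mM (held); free catalyst 20 µM; impurity 5.9 µM

| run | remark |
|---|---|
| oak | the very flask that is asked about, followed so far |
| flask |  |
oak run (percent of the left-handed substrate and right-handed substrate together charged)

| time / s | left-handed product / % | left-handed substrate / % |
|---|---|---|
| 10.0 | 3.7 | 44.7 |
| 15.0 | 8.8 | 42.8 |
| 40.0 | 22.3 | 27.1 |
| 90.0 | 42.6 | 7.6 |

(readings scatter by 1 percentage point)
- apparent order in free catalyst when 5.0% of the left-handed substrate and right-handed substrate together are converted (percent change of the rate of making left-handed product for one percent more free catalyst charged)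
- free catalyst is single-handed; left-handed substrate and right-handed substrate are mirror images of each other, charged as a racemate, each of them at the stated concentration
- at the start none of reagent is dissolved
- candidate steps: reagent + free catalyst + left-handed substrate -> free catalyst + left-handed product; gas <-> reagent; reagent + free catalyst + right-handed substrate -> free catalyst + right-handed product; free catalyst + impurity -> spent catalyst
- no earlier run changes the charge of free catalyst; that part of a forecast is a guess

In this flask, free catalyst plus spent catalyst stays equal to the catalyst charged. If each impurity costs one catalyst, the working fraction of the charge is 70.5% once the impurity has reacted. One percent more catalyst charged then means 1.42 percent more working catalyst. I call this number the lever: with reagent held fixed, it would be the order.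

But is one number enough? Reagent starts undissolved, and the first-order constant of the left-handed substrate moves along the oak run:

| Window | Constant |
|---|---|
| start to 15.0 s | 0.0104 s⁻¹ |
| 40.0 s to 90.0 s | 0.0254 s⁻¹ |

Taking the same working catalyst in both windows, I read their ratio, 0.408, as early reagent against late reagent, with the scatter of the readings. Reagent starts undissolved, and I take it to stay below saturation, so this ratio is a rough upper estimate of the early fraction of saturation.

Now I put reagent where supply balances use, a steady state, and I take supply as proportional to the distance from saturation. The order in working catalyst then equals reagent's fraction of saturation, so the order asked for is the lever times that fraction. My estimate is a value below about 0.579.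

The forecast gives 0.6, saying that “catalyst matters only partly”.

The flask gives 0.33, which is less than my estimate.

    reagent + free catalyst + left-handed substrate → free catalyst + left-handed product (k = 8.40 × 10⁵ M⁻² s⁻¹)
    gas ⇌ reagent, rate k2*(csat - [reagent]) (kL = 0.0600 s⁻¹)
    reagent + free catalyst + right-handed substrate → free catalyst + right-handed product (k = 4.40 × 10⁵ M⁻² s⁻¹)
    free catalyst + impurity → spent catalyst (k = 3.60 × 10⁵ M⁻¹ s⁻¹)

Divided by the lever, the order of this flask at 0.122 min is 0.232 percent per percent of working catalyst. At 0.500 min, in the same flask, reagent stands at 18.3% of saturation.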